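## The problem

The target 20 is quercetin with a 3-methylbut-2-enyl (prenyl) group at C2' of ring B. It is a 3,5,7-trihydroxy-4H-chromen-4-one (rings A and C) joined at C2 to a benzene ring whose contiguous positions C1'–C4' carry the chromone, the prenyl group and two hydroxyls. It has no stereocentre; the only stereochemical element on the way is the geometry of an acrylate, since only the isomer with the acyl group beside the aryloxy group can close ring C. A synthesis must therefore settle the order in which the ring C bonds O1–C2, C4–C4a and C3–O are made, and how the 1,2,3,4-substituted ring B is built. The prenyl alkene is the fragile group: next to the C3' oxygen it cyclises to a chroman under protic or strong Lewis acid, it is reduced under the hydrogenolysis that removes benzyl ethers, and it adds electrophilic halogen and peracids. The free polyphenol is in addition air-sensitive in base. The last deprotection must therefore be neither acidic, reductive nor oxidative, which points to allyl ethers cleaved by zerovalent palladium. These in turn rule out earlier palladium chemistry on any allyl-bearing intermediate, and an aryl bromide ortho to an allyloxy group would moreover undergo 5-exo Heck closure. The feature that makes the key step possible is ring A: O1, O5 and O7 are mutually meta, so in a 3,5-dialkoxyphenyl ether all three oxygens activate the carbon that becomes C4a, and the two carbons ortho to O1 are equivalent. The C3 oxygen is best kept out of that acylation: as an allyl enol ether it would put an allyl vinyl ether with an acyl group at its C2 under a Lewis acid, which invites Claisen rearrangement, and its assembly would need a substitution at a tetrasubstituted alkene carbon.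

## Retrosynthesis

**20 from 19.** The last cut removes only O–allyl bonds, so target 20 comes from tetra-O-allyl flavonol 19. Allyl is preferred to methyl, benzyl or acetal protection because its cleavage by zerovalent palladium and an amine is the one standard phenol deprotection that is neither acidic nor reductive. The C3 hydroxyl needs no protection. The forward reaction has to cleave four aryl allyl ethers, including the one at the hydrogen-bonded 5-position, and leave the C-prenyl group, which has no leaving group, alone.

**19 from 16.** The C3–O bond is cut next, giving flavone 16. Carrying this oxygen through the ring closure as an ether is rejected for the two reasons given above. Flavones are deprotonated selectively at C3, so 16 needs only lithiation, borate trapping and oxidation. Because 16 carries six alkenes, dioxirane and peracid routes to flavonols are excluded and an anionic one is required.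

**16 from 14.** Ring C is opened at C4–C4a: flavone 16 comes from the (Z)-3-aryloxyacrylic acid 14 through its acid chloride 15. This is the ring C bond whose formation is regiochemically trivial, for the symmetry reason above. Cutting O1–C2 instead would require a mono-deprotected, ortho-acylated phloroglucinol. Cutting C2–C1' would require a metal-catalysed coupling on an allyl-protected substrate. Acid 14 is an open-chain vinylogous carbonate built from two separately made arenes. The forward acylation must run under conditions that a prenyl group and four allyl ethers survive: neutral acid chloride formation, low temperature and a proton scavenger.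

**14 from 12 and 9.** Acid 14 is the hydrolysis product of methyl ester 13, and 13 is cut at O1–C2 into ynoate 12 and phenol 9. Conjugate addition of a phenol to an arylpropiolate forms this bond in one step with no leaving group to install, and anti addition delivers the Z geometry that ring closure needs. The two fragments are of similar size, so the route is convergent here.

**12 from 7.** The C3–C4 unit of ynoate 12 is removed in two cuts. The ester carbon (future C4) comes from acylation of acetylide 11 with a chloroformate. The alkyne carbon (future C3) comes from one-carbon homologation of aldehyde 7 through dibromoalkene 10. The aldehyde is the natural oxidation level because that carbon is already present in the commercial bromoaldehyde 1.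

**7 from 1.** Aldehyde 7 is cut at its two O–allyl bonds and at the C2'–C1'' bond. The order is forced: the prenyl group is attached by Stille coupling of bromide 3 with stannane 4 before any allyl ether exists. Catechol 2, from demethylation of 1, is therefore masked as diacetate 3, and the acetates of coupling product 5 are exchanged for allyl ethers through catechol 6. The bromine of 1 marks C2' from the start, so the substitution pattern of ring B is never in question.

**9 from 8.** Phenol 9 is cut at two O–allyl bonds back to phloroglucinol 8. Threefold symmetry means any two oxygens give the same diether; only the degree of alkylation has to be controlled.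

## Roads not taken

Alternative 1: The cut is the C2–C1' bond, made while ring B hangs from O3 through an ester whose carbonyl carbon is the future C1''.
- **Key step:** zerovalent palladium would insert into the C–Br bond of ester A1 and arylate the chromone C2–H, closing the six-membered lactone A2.
- **Merits:** the C3 oxygen is present from the start, the tether fixes the ortho relationship between the C2 link and the future prenyl carbon, and no prenyl group is exposed while the rings are built.
- **Weak points:** after A2 the lactone carbonyl still has to become a benzylic CH2 carrying a 2-methylprop-1-enyl unit. That means reduction, activation and a further C–C coupling next to a free 3-hydroxyl and the C4 carbonyl. The acetal protecting groups of A2 also force an acidic last step beside the ortho-prenyl phenol.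
- **Comparison:** this road is better than the chosen plan in that no separate C3 oxygenation is needed and no Lewis acid ever meets the prenyl group. The chosen plan sets against it a prenyl group complete before the fragments are joined, no functional-group surgery after ring closure, and a neutral end-game.

Alternative 2: The cuts are C4a–C4, C4–C3 and O1–C2 at once.
- **Key step:** iodophenol A3 and arylacetylene A4 would be joined in a carbonylative Sonogashira coupling under PdCl2(PPh3)2, and the resulting ynone would close through the phenol oxygen to flavone A5.
- **Merits:** it is the most convergent of the four plans; two bonds and ring C arise in one flask from simple partners, under basic conditions harmless to the prenyl group.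
- **Weak points:** 5-exo closure at the ynone competes with 6-endo. Carbonyl-free coupling followed by furan formation is a second escape channel, favoured because the electron-rich, doubly ortho-oxygenated iodide A3 is slow in oxidative addition. A5 lacks the C3 hydroxyl, so it needs the same late C3 oxygenation as the chosen plan. Its acetal groups again end in acid, and allyl ethers could not replace them in a palladium-catalysed key step.
- **Comparison:** in step economy of ring construction this road is better (one step against addition, hydrolysis and acylation). The chosen plan sets against it a ring closure that can only give the six-membered ring, and palladium-free assembly that permits the allyl ethers and hence the neutral deprotection.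

Alternative 3: The cut is O1–C8a.
- **Key step:** the enolate oxygen of diketone A6 would displace an ortho fluoride of its trifluorobenzoyl ring under carbonate base, giving difluoroflavonol A7.
- **Merits:** the closure is mild and basic, the two ortho fluorides are equivalent, and the C3 oxygen is carried in as an ether that is not an allyl vinyl ether.
- **Weak points:** A7 carries fluorine where the target has O5 and O7. Two further aromatic substitutions by an oxygen nucleophile are needed, the second slowed by the donor installed in the first. That nucleophile must bear a group removable without acid or hydrogenation, while the acetal groups elsewhere still call for acid.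
- **Comparison:** the ring closure itself is probably more reliable and gentler to the prenyl group than a Lewis acid acylation. The chosen plan sets against this a ring A whose oxygen pattern is bought complete with phloroglucinol, with no late C–F to C–O exchanges.

Key step: step 10

Assumption: compound 1 (the C2-bromination product of isovanillin) and stannane 4 are taken as catalogue chemicals; acrylates 13–15 are drawn as the Z isomers expected from anti addition, and any E isomer formed beside them is carried along because the acyl cation of step 10 can rotate about C2–C3.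

## Route

Step 1
Reactants: 1 2-bromo-3-hydroxy-4-methoxybenzaldehyde
Product: 2 2-bromo-3,4-dihydroxybenzaldehyde
Conditions: BBr3, CH2Cl2, −78 °C to rt; then H2O
Reagents that add atoms: none
Why: Lewis acid ether cleavage: BBr3 binds the methoxy oxygen and bromide removes the methyl group by SN2; the aryl bromide and the aldehyde are inert and no acid-sensitive group is present yet.

Step 2
Reactants: 2 2-bromo-3,4-dihydroxybenzaldehyde
Product: 3 3,4-diacetoxy-2-bromobenzaldehyde
Conditions: Ac2O, pyridine, DMAP (cat.), CH2Cl2, 0 °C to rt
Reagents that add atoms: acetic anhydride, CC(=O)OC(C)=O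
Why: DMAP-catalysed O-acylation; the acetates remove the acidic catechol protons that would protodestannylate the allyl-type stannane in step 3, and unlike allyl ethers they offer zerovalent palladium neither a π-allyl pathway nor a tethered alkene for Heck closure.

Step 3
Reactants: 3 3,4-diacetoxy-2-bromobenzaldehyde; 4 tributyl(3-methylbut-2-en-1-yl)stannane
Product: 5 3,4-diacetoxy-2-(3-methylbut-2-en-1-yl)benzaldehyde
Conditions: Pd(PPh3)4 (5 mol %), toluene, 100 °C
Reagents that add atoms: none
Why: Stille cross-coupling: oxidative addition into C–Br is helped by the ortho formyl group and the electron-poor diacetate ring, and reductive elimination through the less substituted allyl terminus should give the linear prenyl group; the neutral medium leaves acetates and aldehyde untouched.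

Step 4
Reactants: 5 3,4-diacetoxy-2-(3-methylbut-2-en-1-yl)benzaldehyde
Product: 7 3,4-bis(allyloxy)-2-(3-methylbut-2-en-1-yl)benzaldehyde, via 3,4-dihydroxy-2-prenylbenzaldehyde 6 (not isolated)
Conditions: K2CO3, MeOH, rt, argon; evaporate; then allyl bromide, K2CO3, DMF, 40 °C
Reagents that add atoms: allyl bromide, C=CCBr
Why: Base-catalysed methanolysis of the aryl acetates frees catechol 6 as its potassium salt, which is alkylated in the same flask by Williamson ether synthesis; keeping 6 under argon and unisolated avoids air oxidation of the catechol.

Step 5
Reactants: 8 phloroglucinol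
Product: 9 3,5-bis(allyloxy)phenol
Conditions: allyl bromide (2 equiv), K2CO3, DMF, rt
Reagents that add atoms: allyl bromide, C=CCBr
Why: Williamson ether synthesis under statistical control: two equivalents of halide should make the diether the main component, separable by chromatography from mono- and triether, and the polar aprotic medium favours O- over C-alkylation of the phloroglucinol anion.

Step 6
Reactants: 7 3,4-bis(allyloxy)-2-(3-methylbut-2-en-1-yl)benzaldehyde
Product: 10 1,2-bis(allyloxy)-4-(2,2-dibromovinyl)-3-(3-methylbut-2-en-1-yl)benzene
Conditions: CBr4, PPh3, Zn dust, CH2Cl2, rt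
Reagents that add atoms: carbon tetrabromide, BrC(Br)(Br)Br
Why: Corey–Fuchs dibromo-olefination (Wittig reaction of the dibromomethylene ylide); zinc takes up the bromine that would otherwise sit on phosphorus, so the prenyl alkene and the allyl ethers are not exposed to HBr or bromine equivalents.

Step 7
Reactants: 10 1,2-bis(allyloxy)-4-(2,2-dibromovinyl)-3-(3-methylbut-2-en-1-yl)benzene
Product: 12 methyl 3-[3,4-bis(allyloxy)-2-(3-methylbut-2-en-1-yl)phenyl]prop-2-ynoate, via lithium arylacetylide 11 (not isolated)
Conditions: n-BuLi (2.2 equiv), THF, −78 °C; then ClCO2Me, −78 to 0 °C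
Reagents that add atoms: methyl chloroformate, COC(Cl)=O
Why: Second stage of the Corey–Fuchs sequence: bromine–lithium exchange and α-elimination with 1,2-shift give the alkyne, the second equivalent of n-BuLi forms acetylide 11, and C-acylation by the chloroformate gives the ynoate; at −78 °C aryl allyl ethers are not metalated.

Step 8
Reactants: 12 methyl 3-[3,4-bis(allyloxy)-2-(3-methylbut-2-en-1-yl)phenyl]prop-2-ynoate; 9 3,5-bis(allyloxy)phenol
Product: 13 methyl (2Z)-3-[3,5-bis(allyloxy)phenoxy]-3-[3,4-bis(allyloxy)-2-(3-methylbut-2-en-1-yl)phenyl]prop-2-enoate
Conditions: Cs2CO3 (20 mol %), DMF, 60 °C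
Reagents that add atoms: none
Why: Base-catalysed oxa-Michael addition of a phenol to a 3-arylpropiolate, the classical entry to 3-aryloxycinnamates: the phenoxide attacks the aryl-bearing alkyne carbon and anti protonation of the vinyl anion places the ester cis to the aryloxy group (Z); the soft acceptor and the polar aprotic medium favour O- over C-attack.

Step 9
Reactants: 13 methyl (2Z)-3-[3,5-bis(allyloxy)phenoxy]-3-[3,4-bis(allyloxy)-2-(3-methylbut-2-en-1-yl)phenyl]prop-2-enoate
Product: 14 (2Z)-3-[3,5-bis(allyloxy)phenoxy]-3-[3,4-bis(allyloxy)-2-(3-methylbut-2-en-1-yl)phenyl]prop-2-enoic acid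
Conditions: LiOH, THF/MeOH/H2O, rt; then 1 M HCl to pH 4, 0 °C
Reagents that add atoms: lithium hydroxide, [Li+].[OH-]
Why: Ester saponification by acyl–oxygen cleavage; the aryl allyl ethers, the prenyl group and the enol ether linkage tolerate LiOH at room temperature, and the brief cold acidification to pH 4 is too mild to protonate the prenyl alkene.

Step 10
Reactants: 14 (2Z)-3-[3,5-bis(allyloxy)phenoxy]-3-[3,4-bis(allyloxy)-2-(3-methylbut-2-en-1-yl)phenyl]prop-2-enoic acid
Product: 16 5,7-bis(allyloxy)-2-[3,4-bis(allyloxy)-2-(3-methylbut-2-en-1-yl)phenyl]-4H-chromen-4-one, via acryloyl chloride 15 (not isolated)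
Conditions: 1-chloro-N,N,2-trimethylprop-1-en-1-amine, CH2Cl2, 0 °C to rt; then SnCl4 (1.2 equiv), 2,6-di-tert-butyl-4-methylpyridine, CH2Cl2, −78 to −40 °C
Reagents that add atoms: none
Why: The α-chloroenamine converts acid 14 into acid chloride 15 under neutral conditions (the co-product is an amide, not HCl), and SnCl4 then ionises 15 to an acylium ion that the β-aryloxy group stabilises as a ketene–oxocarbenium hybrid. This electrophile attacks the ring A carbon ortho to the ether oxygen, a position that is also ortho and para to the two allyloxy groups, and the hindered pyridine takes the proton from the arenium ion to restore ring A and give flavone 16. The closest known reaction type is the intramolecular Friedel–Crafts acylation by which 3-aryloxycinnamic acids and their chlorides are cyclised to flavones. Ring C closes in a 6-exo mode at the acyl carbon (exo-trig for the complexed acid chloride, exo-dig for the free acylium ion), with the nucleophilic C4a–C8a bond of ring A inside the new ring. No stereocentre is formed. Regioselectivity on ring A is secured by symmetry: the two carbons ortho to O1 are equivalent and the para carbon cannot reach the acyl carbon. Chemoselectivity over ring B rests on geometry and ring size: the Z acid holds the acyl group beside ring A, closure onto ring B would need the E isomer and would form a five-membered ring, and the single-bond character of C2–C3 in the cation lets E material rotate into the productive form. Low temperature, a weakly chelating Lewis acid and the proton scavenger are what should spare the prenyl alkene and the four allyl ethers.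

Step 11
Reactants: 16 5,7-bis(allyloxy)-2-[3,4-bis(allyloxy)-2-(3-methylbut-2-en-1-yl)phenyl]-4H-chromen-4-one
Product: 19 5,7-bis(allyloxy)-2-[3,4-bis(allyloxy)-2-(3-methylbut-2-en-1-yl)phenyl]-3-hydroxy-4H-chromen-4-one, via 3-lithioflavone 17 (not isolated), via flavon-3-ylboronate 18 (not isolated)
Conditions: LiN(i-Pr)2 (commercial solution), THF, −78 °C; B(OMe)3, −78 to 0 °C; then AcOH, 30% H2O2, 0 °C to rt
Reagents that add atoms: hydrogen peroxide, OO
Why: Vinylic lithiation followed by borylation–oxidation: the amide base removes the C3 proton (the established site of flavone lithiation, next to the C4 carbonyl), B(OMe)3 traps anion 17 as boronate 18, and H2O2 in AcOH converts C–B into C–O by 1,2-migration; isolated alkenes are inert to H2O2 without a metal or strong acid, so the prenyl and allyl groups should survive.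

Step 12
Reactants: 19 5,7-bis(allyloxy)-2-[3,4-bis(allyloxy)-2-(3-methylbut-2-en-1-yl)phenyl]-3-hydroxy-4H-chromen-4-one
Product: 20 2-[3,4-dihydroxy-2-(3-methylbut-2-en-1-yl)phenyl]-3,5,7-trihydroxy-4H-chromen-4-one
Conditions: Pd(PPh3)4 (10 mol %), morpholine (excess), THF, rt, argon; dilute acid work-up
Reagents that add atoms: none
Why: Tsuji–Trost deallylation: zerovalent palladium ionises each aryl allyl ether to a π-allyl complex and a phenoxide, and morpholine captures the allyl group irreversibly; the C-prenyl group has no leaving group and is untouched, and the neutral, non-reducing medium under argon protects both the alkene and the oxidation-prone polyphenol.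

## Compound list

1 | 2-bromo-3-hydroxy-4-methoxybenzaldehyde (2-bromoisovanillin) | COc1ccc(C=O)c(Br)c1O | starting material
2 | 2-bromo-3,4-dihydroxybenzaldehyde | Oc1ccc(C=O)c(Br)c1O | intermediate
3 | 3,4-diacetoxy-2-bromobenzaldehyde | CC(=O)Oc1ccc(C=O)c(Br)c1OC(C)=O | intermediate
4 | tributyl(3-methylbut-2-en-1-yl)stannane | CCCC[Sn](CCCC)(CCCC)CC=C(C)C | starting material
5 | 3,4-diacetoxy-2-(3-methylbut-2-en-1-yl)benzaldehyde | CC(=O)Oc1ccc(C=O)c(CC=C(C)C)c1OC(C)=O | intermediate
6 | 3,4-dihydroxy-2-(3-methylbut-2-en-1-yl)benzaldehyde (formed as its potassium salt) | Oc1ccc(C=O)c(CC=C(C)C)c1O | intermediate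
7 | 3,4-bis(allyloxy)-2-(3-methylbut-2-en-1-yl)benzaldehyde | C=CCOc1ccc(C=O)c(CC=C(C)C)c1OCC=C | intermediate
8 | phloroglucinol (benzene-1,3,5-triol) | Oc1cc(O)cc(O)c1 | starting material
9 | 3,5-bis(allyloxy)phenol | Oc1cc(OCC=C)cc(OCC=C)c1 | intermediate
10 | 1,2-bis(allyloxy)-4-(2,2-dibromovinyl)-3-(3-methylbut-2-en-1-yl)benzene | C=CCOc1ccc(C=C(Br)Br)c(CC=C(C)C)c1OCC=C | intermediate
11 | lithium [3,4-bis(allyloxy)-2-(3-methylbut-2-en-1-yl)phenyl]acetylide | [Li]C#Cc1ccc(OCC=C)c(OCC=C)c1CC=C(C)C | intermediate
12 | methyl 3-[3,4-bis(allyloxy)-2-(3-methylbut-2-en-1-yl)phenyl]prop-2-ynoate | COC(=O)C#Cc1ccc(OCC=C)c(OCC=C)c1CC=C(C)C | intermediate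
13 | methyl (2Z)-3-[3,5-bis(allyloxy)phenoxy]-3-[3,4-bis(allyloxy)-2-(3-methylbut-2-en-1-yl)phenyl]prop-2-enoate (ester cis to aryloxy) | COC(=O)/C=C(\Oc1cc(OCC=C)cc(OCC=C)c1)c1ccc(OCC=C)c(OCC=C)c1CC=C(C)C | intermediate
14 | (2Z)-3-[3,5-bis(allyloxy)phenoxy]-3-[3,4-bis(allyloxy)-2-(3-methylbut-2-en-1-yl)phenyl]prop-2-enoic acid (carboxyl cis to aryloxy) | OC(=O)/C=C(\Oc1cc(OCC=C)cc(OCC=C)c1)c1ccc(OCC=C)c(OCC=C)c1CC=C(C)C | intermediate
15 | (2Z)-3-[3,5-bis(allyloxy)phenoxy]-3-[3,4-bis(allyloxy)-2-(3-methylbut-2-en-1-yl)phenyl]prop-2-enoyl chloride | ClC(=O)/C=C(\Oc1cc(OCC=C)cc(OCC=C)c1)c1ccc(OCC=C)c(OCC=C)c1CC=C(C)C | intermediate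
16 | 5,7-bis(allyloxy)-2-[3,4-bis(allyloxy)-2-(3-methylbut-2-en-1-yl)phenyl]-4H-chromen-4-one (5,7,3',4'-tetra-O-allyl-2'-prenylflavone) | CC(C)=CCc1c(-c2cc(=O)c3c(OCC=C)cc(OCC=C)cc3o2)ccc(OCC=C)c1OCC=C | intermediate
17 | 3-lithio derivative of flavone 16 | CC(C)=CCc1c(-c2oc3cc(OCC=C)cc(OCC=C)c3c(=O)c2[Li])ccc(OCC=C)c1OCC=C | intermediate
18 | dimethyl {5,7-bis(allyloxy)-2-[3,4-bis(allyloxy)-2-(3-methylbut-2-en-1-yl)phenyl]-4-oxo-4H-chromen-3-yl}boronate | CC(C)=CCc1c(-c2oc3cc(OCC=C)cc(OCC=C)c3c(=O)c2B(OC)OC)ccc(OCC=C)c1OCC=C | intermediate
19 | 5,7-bis(allyloxy)-2-[3,4-bis(allyloxy)-2-(3-methylbut-2-en-1-yl)phenyl]-3-hydroxy-4H-chromen-4-one (5,7,3',4'-tetra-O-allyl-2'-prenylflavonol) | CC(C)=CCc1c(-c2oc3cc(OCC=C)cc(OCC=C)c3c(=O)c2O)ccc(OCC=C)c1OCC=C | intermediate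
20 | 2-[3,4-dihydroxy-2-(3-methylbut-2-en-1-yl)phenyl]-3,5,7-trihydroxy-4H-chromen-4-one (2'-prenylquercetin) | CC(C)=CCc1c(-c2oc3cc(O)cc(O)c3c(=O)c2O)ccc(O)c1O | target

## Step count and risk

Total step count: 12. Longest linear sequence: 11 steps (1 to 20 through steps 1–4 and 6–12); step 5 is a one-step side branch to phenol 9.

**Step 10 (key step).**
- What may go wrong: protonation of the prenyl alkene by the HCl/SnCl4 couple, leading to hydrochlorination or to cyclisation onto O3' with loss of its allyl group. Chelation-assisted cleavage of the 5-O-allyl ether may follow once the C4 carbonyl exists; this is harmless for the end product but costs base in step 11. E-configured material may also close onto ring B before it rotates.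
- Fallback: an acid-free closure of ring C at O1–C2, setting out from dibromoalkene 10 and phenol 9 and returning at flavone 16. Phenol 9 is ortho-formylated (MgCl2, Et3N, paraformaldehyde, MeCN; the two ortho positions are equivalent) to 2-hydroxy-4,6-bis(allyloxy)benzaldehyde F1. F1 is deprotonated with NaH and treated with acetylide 11, made from 10 as in step 7, to give the racemic propargylic alcohol F2. MnO2 oxidises this to the 2-hydroxyaryl ynone F3. Et2NH in EtOH adds to the ynone, and the enaminone closes 6-endo through the phenol oxygen to give 16.

**Step 11.**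
- What may go wrong: incomplete lithiation at C3, ring opening of the 3-lithiochromone by β-elimination of the phenoxide on warming, or protodeboronation before the oxidant arrives.
- Fallback: the C3 oxygen is carried in before ring closure, setting out from aldehyde 7 and phenol 9 and returning at target 20.
  - Methyl glycolate is O-allylated (allyl bromide, Ag2O) to methyl 2-(allyloxy)acetate F4.
  - The lithium enolate of F4 (LiN(i-Pr)2, THF, −78 °C) adds to 7 to give the aldol adduct F5 as a diastereomer mixture.
  - Dess–Martin oxidation gives the β-keto ester F6.
  - KN(SiMe3)2 and PhNTf2 give the enol triflate F7, with triflyloxy cis to the ester from the chelated enolate.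
  - The cesium salt of 9 displaces triflate by addition–elimination to give the 2-(allyloxy)-3-aryloxyacrylate F8.
  - LiOH gives the acid F9.
  - Activation and SnCl4 as in step 10 close ring C to the penta-O-allyl flavonol F10.
  - Pd(PPh3)4 and morpholine as in step 12 give 20.
- This detour is held in reserve because its substitution occurs at a tetrasubstituted alkene carbon and its acylation substrate is an allyl vinyl ether.

**Step 8.**
- What may go wrong: slow conjugate addition, because the para allyloxy group deactivates the ynoate and the ortho prenyl group shields it; attack through a ring carbon of the ambident phenoxide; or drift to the E acrylate by reversible addition.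
- Fallback: a stronger acceptor with the oxidation level adjusted afterwards, setting out from dibromoalkene 10 and phenol 9 and returning at acid 14, so that step 9 is skipped. Acetylide 11 is quenched with DMF and then aqueous KH2PO4 to give the ynal F11. Phenol 9 adds at room temperature with catalytic Et3N to give the (Z)-3-aryloxy enal F12. Pinnick oxidation (NaClO2, NaH2PO4, excess 2-methyl-2-butene) gives 14.

**Step 3.**
- What may go wrong: transfer of the prenyl group through its tertiary terminus, protodestannylation, or slow oxidative addition at the doubly ortho-substituted bromide.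
- Fallback: the prenyl group is built in two operations, setting out from diacetate 3 and returning at 5. Stille coupling of 3 with allyltributylstannane, which has no regiochemical ambiguity, gives 2-allyl-3,4-diacetoxybenzaldehyde F13. Olefin cross-metathesis with 2-methyl-2-butene (second-generation Grubbs catalyst, (H2IMes)(PCy3)Cl2Ru=CHPh) turns the allyl into the prenyl group at a stage where the molecule has no other alkene, giving 5.

## Further compounds

F1 | step 10 | 2-hydroxy-4,6-bis(allyloxy)benzaldehyde | O=Cc1c(O)cc(OCC=C)cc1OCC=C
F2 | step 10 | 1-[2-hydroxy-4,6-bis(allyloxy)phenyl]-3-[3,4-bis(allyloxy)-2-(3-methylbut-2-en-1-yl)phenyl]prop-2-yn-1-ol (racemic) | OC(C#Cc1ccc(OCC=C)c(OCC=C)c1CC=C(C)C)c1c(O)cc(OCC=C)cc1OCC=C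
F3 | step 10 | 1-[2-hydroxy-4,6-bis(allyloxy)phenyl]-3-[3,4-bis(allyloxy)-2-(3-methylbut-2-en-1-yl)phenyl]prop-2-yn-1-one | O=C(C#Cc1ccc(OCC=C)c(OCC=C)c1CC=C(C)C)c1c(O)cc(OCC=C)cc1OCC=C
F4 | step 11 | methyl 2-(allyloxy)acetate | COC(=O)COCC=C
F5 | step 11 | methyl 2-(allyloxy)-3-[3,4-bis(allyloxy)-2-(3-methylbut-2-en-1-yl)phenyl]-3-hydroxypropanoate (racemic, both diastereomers) | COC(=O)C(OCC=C)C(O)c1ccc(OCC=C)c(OCC=C)c1CC=C(C)C
F6 | step 11 | methyl 2-(allyloxy)-3-[3,4-bis(allyloxy)-2-(3-methylbut-2-en-1-yl)phenyl]-3-oxopropanoate | COC(=O)C(OCC=C)C(=O)c1ccc(OCC=C)c(OCC=C)c1CC=C(C)C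
F7 | step 11 | methyl (2E)-2-(allyloxy)-3-[3,4-bis(allyloxy)-2-(3-methylbut-2-en-1-yl)phenyl]-3-(trifluoromethylsulfonyloxy)prop-2-enoate (ester cis to triflyloxy) | COC(=O)/C(OCC=C)=C(\OS(=O)(=O)C(F)(F)F)c1ccc(OCC=C)c(OCC=C)c1CC=C(C)C
F8 | step 11 | methyl (2E)-2-(allyloxy)-3-[3,5-bis(allyloxy)phenoxy]-3-[3,4-bis(allyloxy)-2-(3-methylbut-2-en-1-yl)phenyl]prop-2-enoate (ester cis to aryloxy) | COC(=O)/C(OCC=C)=C(\Oc1cc(OCC=C)cc(OCC=C)c1)c1ccc(OCC=C)c(OCC=C)c1CC=C(C)C
F9 | step 11 | (2E)-2-(allyloxy)-3-[3,5-bis(allyloxy)phenoxy]-3-[3,4-bis(allyloxy)-2-(3-methylbut-2-en-1-yl)phenyl]prop-2-enoic acid (carboxyl cis to aryloxy) | OC(=O)/C(OCC=C)=C(\Oc1cc(OCC=C)cc(OCC=C)c1)c1ccc(OCC=C)c(OCC=C)c1CC=C(C)C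
F10 | step 11 | 3,5,7-tris(allyloxy)-2-[3,4-bis(allyloxy)-2-(3-methylbut-2-en-1-yl)phenyl]-4H-chromen-4-one | CC(C)=CCc1c(-c2oc3cc(OCC=C)cc(OCC=C)c3c(=O)c2OCC=C)ccc(OCC=C)c1OCC=C
F11 | step 8 | 3-[3,4-bis(allyloxy)-2-(3-methylbut-2-en-1-yl)phenyl]prop-2-ynal | O=CC#Cc1ccc(OCC=C)c(OCC=C)c1CC=C(C)C
F12 | step 8 | (2Z)-3-[3,5-bis(allyloxy)phenoxy]-3-[3,4-bis(allyloxy)-2-(3-methylbut-2-en-1-yl)phenyl]prop-2-enal (formyl cis to aryloxy) | O=C/C=C(\Oc1cc(OCC=C)cc(OCC=C)c1)c1ccc(OCC=C)c(OCC=C)c1CC=C(C)C
F13 | step 3 | 2-allyl-3,4-diacetoxybenzaldehyde | CC(=O)Oc1ccc(C=O)c(CC=C)c1OC(C)=O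
A1 | alternative 1 | 5,7-bis(methoxymethoxy)-4-oxo-4H-chromen-3-yl 6-bromo-2,3-bis(methoxymethoxy)benzoate | O=C(Oc1coc2cc(OCOC)cc(OCOC)c2c1=O)c1c(Br)ccc(OCOC)c1OCOC
A2 | alternative 1 | tetra-O-methoxymethyl lactone-bridged 2-arylchromone (six-membered lactone from O3 through the carbonyl carbon to C2' of ring B) | O=C1Oc2c(-c3ccc(OCOC)c(OCOC)c31)oc1cc(OCOC)cc(OCOC)c1c2=O
A3 | alternative 2 | 2-iodo-3,5-bis(methoxymethoxy)phenol | Oc1cc(OCOC)cc(OCOC)c1I
A4 | alternative 2 | 1-ethynyl-3,4-bis(methoxymethoxy)-2-(3-methylbut-2-en-1-yl)benzene | C#Cc1ccc(OCOC)c(OCOC)c1CC=C(C)C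
A5 | alternative 2 | 5,7-bis(methoxymethoxy)-2-[3,4-bis(methoxymethoxy)-2-(3-methylbut-2-en-1-yl)phenyl]-4H-chromen-4-one | CC(C)=CCc1c(-c2cc(=O)c3c(OCOC)cc(OCOC)cc3o2)ccc(OCOC)c1OCOC
A6 | alternative 3 | 1-[3,4-bis(methoxymethoxy)-2-(3-methylbut-2-en-1-yl)phenyl]-2-(methoxymethoxy)-3-(2,4,6-trifluorophenyl)propane-1,3-dione (racemic) | CC(C)=CCc1c(C(=O)C(OCOC)C(=O)c2c(F)cc(F)cc2F)ccc(OCOC)c1OCOC
A7 | alternative 3 | 5,7-difluoro-3-(methoxymethoxy)-2-[3,4-bis(methoxymethoxy)-2-(3-methylbut-2-en-1-yl)phenyl]-4H-chromen-4-one | CC(C)=CCc1c(-c2oc3cc(F)cc(F)c3c(=O)c2OCOC)ccc(OCOC)c1OCOC
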